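## Retrosynthetic overview

1. Target 23 ⇐ diene diester 21 (β-epoxide installed last via a bromohydrin) ⇐ tricyclic ketone 19 (C2 ketone → 2S alcohol → butanoate).
2. 19 ⇐ acyclic tetraene 18: one intramolecular Diels–Alder reaction closes the cyclohexene (C1–C10, C13–C14) and the ten-membered carbocycle together and sets C1, C10 and C14 from C7.
3. 18 ⇐ alkyl iodide 13 + thioester 16 (Fukuyama ketone synthesis brings in the (Z)-β-acetoxy enone dienophile last).
4. 13 ⇐ butenolide 9 (diene arm by cross-metathesis and methylenation) ⇐ propargylic diol 5 by hydroxyl-directed anti-allylmagnesiation and CO2 trapping.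
5. 5 ⇐ anhydromevalonolactone 1 (Z-alkene, C3–C7) + propyne 3. Ring order: butenolide, then six- and ten-membered rings in one step, then epoxide.

Assumption: briarane numbering is used (C1 quaternary with Me-15; C2 CH–O-butanoate; C5(Me-16)=C6; C7 lactone CH–O; C8=C17(Me-18)–C19(=O)O; C9 CH2; C10 ring-fusion CH; C11(Me-20)/C12 epoxide; C14 CH–OAc), β means the face of Me-15, and the ProPhenol antipode in step 2 is the one that gives the 5R alcohol (to be confirmed by Mosher analysis).

## Route

Step 1
Reactants: 1 4-methyl-5,6-dihydro-2H-pyran-2-one (anhydromevalonolactone)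
Product: 2 4-methyl-5,6-dihydro-2H-pyran-2-ol (lactol, racemic at the hemiacetal carbon)
Conditions: i-Bu2AlH (1.1 equiv), CH2Cl2, −78 °C; aq. potassium sodium tartrate
Reagents that add atoms: none
Why: Partial 1,2-reduction of an α,β-unsaturated δ-lactone with DIBAL-H stops at the lactol at −78 °C, and the ring keeps the future C5=C6 alkene Z with Me-16 and the C3 oxygen handle in place.

Step 2
Reactants: 2 4-methyl-5,6-dihydro-2H-pyran-2-ol; 3 propyne
Product: 5 (3Z,5R)-3-methyloct-3-en-6-yne-1,5-diol, via open-chain hydroxy-enal 4 (not isolated)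
Conditions: (S,S)-ProPhenol (20 mol%), Me2Zn (4 equiv), Ph3P=O (40 mol%), 3 (3 equiv), PhMe, 0 → 4 °C, 48 h; aq. NH4Cl
Reagents that add atoms: none
Why: Zinc–ProPhenol (Trost) asymmetric alkynylation of an enal, in which the zinc lactolate opens to the conjugated (Z)-enal 4 and the chiral dinuclear zinc alkynylide adds to one aldehyde face to set the carbinol that becomes C7 as R.

Step 3
Reactants: 5 (3Z,5R)-3-methyloct-3-en-6-yne-1,5-diol; 6 allylmagnesium chloride
Product: 9 (5R)-5-[(1Z)-4-hydroxy-2-methylbut-1-en-1-yl]-3-methyl-4-(prop-2-en-1-yl)furan-2(5H)-one, via alkenylmagnesium chelate 7 (not isolated), via hydroxy acid 8 (not isolated)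
Conditions: 6 (5 equiv, 2 M in THF), THF/PhMe, 65 °C, 6 h; CO2 (gas), −30 → 0 °C; 2 M HCl, rt
Reagents that add atoms: carbon dioxide, O=C=O
Why: Hydroxyl-directed anti-carbomagnesiation of a propargylic alkoxide (Eisch/Fallis type) delivers allyl to the alkyne carbon next to the carbinol and leaves magnesium on the methyl-bearing carbon cis to the alkoxide, so carboxylation and acidification give the Z-γ-hydroxy acid 8 that lactonises to the tetrasubstituted butenolide with C7 untouched.

Step 4
Reactants: 9 (5R)-5-[(1Z)-4-hydroxy-2-methylbut-1-en-1-yl]-3-methyl-4-(prop-2-en-1-yl)furan-2(5H)-one; 10 methacrolein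
Product: 11 (2E)-4-{(2R)-2-[(1Z)-4-hydroxy-2-methylbut-1-en-1-yl]-4-methyl-5-oxo-2,5-dihydrofuran-3-yl}-2-methylbut-2-enal
Conditions: 10 (8 equiv), second-generation Hoveyda–Grubbs catalyst (5 mol%), 1,4-benzoquinone (10 mol%), CH2Cl2, 40 °C
Reagents that add atoms: none
Why: Olefin cross-metathesis of the only monosubstituted alkene with methacrolein gives the trisubstituted (E)-enal under thermodynamic control, the tri- and tetrasubstituted alkenes being inert and benzoquinone suppressing allyl isomerisation.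

Step 5
Reactants: 11 (2E)-4-{(2R)-2-[(1Z)-4-hydroxy-2-methylbut-1-en-1-yl]-4-methyl-5-oxo-2,5-dihydrofuran-3-yl}-2-methylbut-2-enal
Product: 12 (5R)-5-[(1Z)-4-hydroxy-2-methylbut-1-en-1-yl]-3-methyl-4-[(2E)-3-methylpenta-2,4-dien-1-yl]furan-2(5H)-one
Conditions: Zn, CH2Br2, TiCl4 (Takai–Lombardo reagent, 4 equiv), THF/CH2Cl2, 0 °C → rt
Reagents that add atoms: dibromomethane, BrCBr
Why: Takai–Lombardo methylenation turns the enal into the terminal 1,3-diene under non-basic conditions, so neither the acidic C7–H nor the doubly allylic C9 methylene is deprotonated and the E geometry is kept.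

Step 6
Reactants: 12 (5R)-5-[(1Z)-4-hydroxy-2-methylbut-1-en-1-yl]-3-methyl-4-[(2E)-3-methylpenta-2,4-dien-1-yl]furan-2(5H)-one
Product: 13 (5R)-5-[(1Z)-4-iodo-2-methylbut-1-en-1-yl]-3-methyl-4-[(2E)-3-methylpenta-2,4-dien-1-yl]furan-2(5H)-one
Conditions: PPh3, I2, imidazole, CH2Cl2, 0 °C, dark
Reagents that add atoms: iodine, II
Why: Appel-type (Garegg–Samuelsson) iodination converts the primary alcohol into the iodide by SN2 displacement of the oxyphosphonium ion without touching the alkenes or the lactone.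

Step 7
Reactants: 14 S-ethyl propanethioate
Product: 16 S-ethyl (2Z)-3-(acetyloxy)-2-methylprop-2-enethioate, via lithium formyl enolate 15 (not isolated)
Conditions: LiN(iPr)2 (1.05 equiv), THF, −78 °C; HCO2Et (1.2 equiv), −78 → −40 °C; AcCl (1.5 equiv), −78 °C
Reagents that add atoms: ethyl formate, CCOC=O; acetyl chloride, CC(Cl)=O
Why: Crossed Claisen formylation of the thioester enolate gives the lithium-chelated (U-shaped) formyl enolate 15, and kinetic O-acetylation at −78 °C traps that geometry as the (Z)-enol acetate (acetoxy cis to the acyl group) needed for the cis C2/C14-O relationship.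

Step 8
Reactants: 13 (5R)-5-[(1Z)-4-iodo-2-methylbut-1-en-1-yl]-3-methyl-4-[(2E)-3-methylpenta-2,4-dien-1-yl]furan-2(5H)-one; 16 S-ethyl (2Z)-3-(acetyloxy)-2-methylprop-2-enethioate
Product: 18 (1Z,6Z)-2,6-dimethyl-7-{(2R)-4-methyl-3-[(2E)-3-methylpenta-2,4-dien-1-yl]-5-oxo-2,5-dihydrofuran-2-yl}-3-oxohepta-1,6-dien-1-yl acetate, via alkylzinc iodide 17 (not isolated)
Conditions: Zn dust (activated, 3 equiv), THF/DMA, 35 °C; then 16 (1.3 equiv), PdCl2(PPh3)2 (10 mol%), PhMe, rt, 30 min
Reagents that add atoms: none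
Why: Fukuyama ketone synthesis couples the weakly basic alkylzinc iodide with the thioester at palladium to give the ketone without over-addition and with retention of the enol acetate geometry, while the short reaction at room temperature leaves the C7–H, the hindered allylic lactone and the enol ester intact.

Step 9
Reactants: 18 (1Z,6Z)-2,6-dimethyl-7-{(2R)-4-methyl-3-[(2E)-3-methylpenta-2,4-dien-1-yl]-5-oxo-2,5-dihydrofuran-2-yl}-3-oxohepta-1,6-dien-1-yl acetate
Product: 19 (1R,5Z,7R,10S,14S)-14-acetoxy-2-oxobriara-5,8(17),11-trien-19,7-olide (trans-fused; Me-15 β, H-10 α, 14-OAc α)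
Conditions: Me2AlCl (3 equiv), CH2Cl2 (1 mM), −40 °C → rt, 48 h; aq. potassium sodium tartrate
Reagents that add atoms: none
Why: Proposed new method: a Lewis-acid-promoted intramolecular Diels–Alder macrocyclisation (closest known type: the intramolecular Diels–Alder closures of eleven-membered carbocycles used for cytochalasans) in which ketone-bound Me2AlCl lowers the dienophile LUMO, the tether pre-organised by the planar butenolide and the Z-C5=C6 alkene enforces C1–C10/C13–C14 bonding in line with the "ortho" preference of a 1-alkyl diene, the E-diene reacting through the methyl-endo/ketone-exo transition state gives the trans ring fusion (Me-15 cis to C9), suprafacial addition to the Z-dienophile places 14-OAc cis to C2, and the C7 centre, held by A(1,3) strain with C7–H in the alkene plane, is expected (not proven) to direct the dienophile to the diene face that gives 1R,10S,14S.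

Step 10
Reactants: 19 (1R,5Z,7R,10S,14S)-14-acetoxy-2-oxobriara-5,8(17),11-trien-19,7-olide
Product: 20 (1S,2S,5Z,7R,10S,14S)-14-acetoxy-2-hydroxybriara-5,8(17),11-trien-19,7-olide
Conditions: (R)-2-methyl-CBS-oxazaborolidine (0.5 equiv), catecholborane (2.5 equiv), PhMe, −60 → −30 °C; MeOH, pH 7 buffer
Reagents that add atoms: none
Why: Corey–Bakshi–Shibata reduction under reagent control, with quaternary C1 as the large and C3H2 as the small ketone substituent, makes the (R)-catalyst deliver hydride to give the 2S alcohol, while catecholborane at low temperature neither hydroborates the alkenes nor reduces the esters.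

Step 11
Reactants: 20 (1S,2S,5Z,7R,10S,14S)-14-acetoxy-2-hydroxybriara-5,8(17),11-trien-19,7-olide
Product: 21 (1S,2S,5Z,7R,10S,14S)-14-acetoxy-2-butanoyloxybriara-5,8(17),11-trien-19,7-olide
Conditions: (PrCO)2O (3 equiv), DMAP (0.2 equiv), pyridine, CH2Cl2, 0 °C → rt
Reagents that add atoms: butanoic anhydride, CCCC(=O)OC(=O)CCC
Why: DMAP-catalysed (Steglich-type) acylation esterifies the hindered secondary alcohol with retention at C2, and the weak base and low temperature avoid C7 epimerisation and 14-O to 2-O acetyl migration.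

Step 12
Reactants: 21 (1S,2S,5Z,7R,10S,14S)-14-acetoxy-2-butanoyloxybriara-5,8(17),11-trien-19,7-olide
Product: 23 (1S,2S,5Z,7R,10R,11R,12S,14S)-14-acetoxy-2-butanoyloxy-11,12-epoxybriara-5,8(17)-dien-19,7-olide (CNP0220791.2), via bromohydrin 22 (not isolated)
Conditions: NBS (1.05 equiv), THF/H2O (4:1), 0 °C, dark; then Ag2O (2 equiv), rt
Reagents that add atoms: water, O; N-bromosuccinimide, O=C1CCC(=O)N1Br (its bromine is carried only in 22)
Why: Bromohydrin formation and ring closure (the sequence used for steroid 5β,6β-epoxides) works because the electron-richer C11=C12 alkene reacts before the C5=C6 alkene deactivated by the allylic lactone oxygen, water opens the α-bromonium ion at tertiary C11 in the trans-diaxial (Fürst–Plattner) and Markovnikov sense to give 11β-OH/12α-Br, and silver-assisted SN2 closure with inversion at C12 gives the 11β,12β-epoxide.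

## Compound list

1 | 4-methyl-5,6-dihydro-2H-pyran-2-one (anhydromevalonolactone) | CC1=CC(=O)OCC1 | starting material
2 | 4-methyl-5,6-dihydro-2H-pyran-2-ol (racemic lactol) | CC1=CC(O)OCC1 | intermediate
3 | propyne | CC#C | starting material
4 | (2Z)-5-hydroxy-3-methylpent-2-enal (open-chain tautomer of 2, reacting as its zinc alkoxide) | O=C/C=C(C)\CCO | intermediate (not isolated)
5 | (3Z,5R)-3-methyloct-3-en-6-yne-1,5-diol | CC#C[C@H](O)/C=C(C)\CCO | intermediate
6 | allylmagnesium chloride | C=CC[Mg]Cl | starting material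
7 | alkenylmagnesium chelate from anti-allylmagnesiation of 5 (ClMgO on C7 and C3, ClMg on C17 cis to the C7 alkoxide, allyl on C8; 7R, 5Z) | C=CC/C(=C(C)/[Mg]Cl)[C@H](O[Mg]Cl)/C=C(C)\CCO[Mg]Cl | intermediate (not isolated)
8 | (2Z,4R,5Z)-4,8-dihydroxy-2,6-dimethyl-3-(prop-2-en-1-yl)octa-2,5-dienoic acid | C=CC/C(=C(C)/C(=O)O)[C@H](O)/C=C(C)\CCO | intermediate (not isolated)
9 | (5R)-5-[(1Z)-4-hydroxy-2-methylbut-1-en-1-yl]-3-methyl-4-(prop-2-en-1-yl)furan-2(5H)-one | C=CCC1=C(C)C(=O)O[C@@H]1/C=C(C)\CCO | intermediate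
10 | methacrolein (2-methylprop-2-enal) | CC(=C)C=O | starting material
11 | (2E)-4-{(2R)-2-[(1Z)-4-hydroxy-2-methylbut-1-en-1-yl]-4-methyl-5-oxo-2,5-dihydrofuran-3-yl}-2-methylbut-2-enal | O=C/C(C)=C/CC1=C(C)C(=O)O[C@@H]1/C=C(C)\CCO | intermediate
12 | (5R)-5-[(1Z)-4-hydroxy-2-methylbut-1-en-1-yl]-3-methyl-4-[(2E)-3-methylpenta-2,4-dien-1-yl]furan-2(5H)-one | C=C/C(C)=C/CC1=C(C)C(=O)O[C@@H]1/C=C(C)\CCO | intermediate
13 | (5R)-5-[(1Z)-4-iodo-2-methylbut-1-en-1-yl]-3-methyl-4-[(2E)-3-methylpenta-2,4-dien-1-yl]furan-2(5H)-one | C=C/C(C)=C/CC1=C(C)C(=O)O[C@@H]1/C=C(C)\CCI | intermediate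
14 | S-ethyl propanethioate | CCC(=O)SCC | starting material
15 | lithium (1Z)-3-(ethylsulfanyl)-2-methyl-3-oxoprop-1-en-1-olate | CCSC(=O)/C(C)=C\[O-].[Li+] | intermediate (not isolated)
16 | S-ethyl (2Z)-3-(acetyloxy)-2-methylprop-2-enethioate | CCSC(=O)/C(C)=C\OC(C)=O | intermediate
17 | alkylzinc iodide from 13 (C–I replaced by C–ZnI) | C=C/C(C)=C/CC1=C(C)C(=O)O[C@@H]1/C=C(C)\CC[Zn]I | intermediate (not isolated)
18 | (1Z,6Z)-2,6-dimethyl-7-{(2R)-4-methyl-3-[(2E)-3-methylpenta-2,4-dien-1-yl]-5-oxo-2,5-dihydrofuran-2-yl}-3-oxohepta-1,6-dien-1-yl acetate | CC(=O)O/C=C(C)\C(=O)CC/C(C)=C\[C@H]1OC(=O)C(C)=C1C/C=C(C)/C=C | intermediate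
19 | (1R,5Z,7R,10S,14S)-14-acetoxy-2-oxobriara-5,8(17),11-trien-19,7-olide | O=C1CC/C(C)=C\[C@H]2OC(=O)C(C)=C2C[C@H]2C(C)=CC[C@H](OC(C)=O)[C@]12C | intermediate
20 | (1S,2S,5Z,7R,10S,14S)-14-acetoxy-2-hydroxybriara-5,8(17),11-trien-19,7-olide | O[C@H]1CC/C(C)=C\[C@H]2OC(=O)C(C)=C2C[C@H]2C(C)=CC[C@H](OC(C)=O)[C@]12C | intermediate
21 | (1S,2S,5Z,7R,10S,14S)-14-acetoxy-2-butanoyloxybriara-5,8(17),11-trien-19,7-olide | CCCC(=O)O[C@H]1CC/C(C)=C\[C@H]2OC(=O)C(C)=C2C[C@H]2C(C)=CC[C@H](OC(C)=O)[C@]12C | intermediate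
22 | (1S,2S,5Z,7R,10R,11R,12R,14S)-14-acetoxy-12-bromo-2-butanoyloxy-11-hydroxybriara-5,8(17)-dien-19,7-olide (11β-OH, 12α-Br) | CCCC(=O)O[C@H]1CC/C(C)=C\[C@H]2OC(=O)C(C)=C2C[C@H]2[C@@](C)(O)[C@H](Br)C[C@H](OC(C)=O)[C@]12C | intermediate (not isolated)
23 | (1S,2S,5Z,7R,10R,11R,12S,14S)-14-acetoxy-2-butanoyloxy-11,12-epoxybriara-5,8(17)-dien-19,7-olide (CNP0220791.2) | CCCC(=O)O[C@H]1CC/C(C)=C\[C@H]2OC(=O)C(C)=C2C[C@H]2[C@@]3(C)O[C@H]3C[C@H](OC(C)=O)[C@]12C | target

## Step count and risks

Total steps: 12. Longest linear sequence: 11 (steps 1–6 and 8–12; step 7 is a one-step side branch).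

**Step 9 (most likely to fail).** The ten-membered ring may close too slowly, the ring fusion or the facial relay from C7 may go the wrong way, and the Lewis acid may scramble the Z-enol acetate or ionise the allylic lactone. The fallback sets out from 13 and 16 and comes back at 19, reversing the ring order. An intermolecular Diels–Alder reaction of the diene of 13 with thioester 16 under a chiral oxazaborolidinium triflimide catalyst (catalyst control of the diene face, CH2Cl2, −40 °C) gives the cyclohexene thioester F1. Zinc insertion into its primary iodide gives the alkylzinc iodide F2. An intramolecular Fukuyama coupling (PdCl2(PPh3)2, PhMe, 1 mM, slow addition) then closes the ten-membered ketone and gives 19.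

**Step 2.** The substrate is a lactol, and ring–chain equilibrium plus the free zinc alkoxide may lower rate and enantioselectivity. The fallback sets out from 1 and comes back at 5, so step 1 is not needed. Lithium propynide (from 3 and n-BuLi, THF, −78 °C) opens the lactone to the hydroxy ynone (5Z)-8-hydroxy-6-methyloct-5-en-2-yn-4-one F3. Midland reduction with (R)-Alpine-Borane (alkynyl as the small group) then sets the 5R carbinol by reagent-controlled ketone reduction instead of C–C bond formation and gives 5.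

**Step 12.** The C5=C6 alkene may compete, and the diaxial opening depends on the half-chair with Me-15 and 14-OAc axial. The fallback sets out from 21 and comes back at 23; new compound on the way: none F0. It replaces the halohydrin/displacement sequence by direct, catalyst-controlled oxygen transfer from a chiral dioxirane: Shi fructose-derived ketone (the enantiomer matched to the β face), Oxone (2KHSO5·KHSO4·K2SO4), K2CO3 buffer, MeCN/dimethoxymethane/H2O, 0 °C.

Further compounds
F1 | step 9 | S-ethyl (1R,2S,6S)-2-(acetyloxy)-6-({(2R)-2-[(1Z)-4-iodo-2-methylbut-1-en-1-yl]-4-methyl-5-oxo-2,5-dihydrofuran-3-yl}methyl)-1,5-dimethylcyclohex-4-ene-1-carbothioate | ICC/C(C)=C\[C@H]1OC(=O)C(C)=C1C[C@H]1C(C)=CC[C@H](OC(C)=O)[C@]1(C)C(=O)SCC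
F2 | step 9 | alkylzinc iodide from F1 (C–I replaced by C–ZnI) | I[Zn]CC/C(C)=C\[C@H]1OC(=O)C(C)=C1C[C@H]1C(C)=CC[C@H](OC(C)=O)[C@]1(C)C(=O)SCC
F3 | step 2 | (5Z)-8-hydroxy-6-methyloct-5-en-2-yn-4-one | CC#CC(=O)/C=C(C)\CCO
F0 | step 12 | none | none
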